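No rate constant is on hand for this flask, so I read two constants off the earlier runs and reckon with the fraction left.

common to all: substrate 20 mM
- birch: reagent 0.64 equiv; run made earlier
- alder: reagent 1.3 equiv; run made earlier
- ash: reagent 3.5 equiv; run made earlier
- Saturday's: reagent 3.00 equiv; time 30 h
- Tuesday's: reagent 0.500 equiv; time 30 h
- Friday's: reagent 1.20 equiv; time 30 h

| run | time / h | double product / % | substrate / % |
|---|---|---|---|
| birch | 2.50 | 4 | 68 |
| birch | 5.00 | 1 | 55 |
| birch | 8.00 | 3 | 53 |
| birch | 15.0 | 4 | 46 |
| birch | 30.0 | 4 | 40 |
| alder | 2.50 | 6 | 43 |
| alder | 8.00 | 8 | 20 |
| alder | 15.0 | 11 | 9 |
| alder | 20.0 | 13 | 9 |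
| alder | 30.0 | 16 | 7 |
| ash | 2.50 | 18 | 14 |
| ash | 5.00 | 14 | 1 |
| ash | 8.00 | 13 | 0 |
| ash | 15.0 | 13 | 1 |
| ash | 30.0 | 14 | 0 |

(readings scatter by 1.5 percentage points)

- which of these holds the largest part of the substrate at the end of Saturday's (tris adduct / first product / double product / substrate)
- which of these holds the largest part of the substrate at the end of Tuesday's (tris adduct / first product / double product / substrate)
- which of these holds the largest part of the substrate at the end of Friday's (tris adduct / first product / double product / substrate)
- amount of double product at the end of Tuesday's, in percent of the substrate charged

- the earlier runs were read with a standard deviation of 1.5 percentage points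
- a reading or a percentage of double product counts all its forms, free or not

- At 30.0 h the birch run has lost 60.0% of its substrate and shows 4% double product; one reagent per substrate lost and a second per double product come to 64.0% of the substrate charged, against a charge of 0.64 equiv.
- From birch I read 1.07, the reagent price: reagent paid per substrate lost. Its excess over one I take as the double product made per substrate lost, counting no tris adduct.
- At that price, I reckon from birch's first reading that 46.7% of its reagent is left at 2.50 h. The logarithmic fall, divided by that time and the mean substrate fraction, gives 0.363 /h.
- Tuesday's substrate starts down at a slope of 0.170 /h, in fractions of the charge.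
- Reagent is the limiting reagent in Tuesday's, because its charge buys 0.469 of the substrate. I therefore put the level of Tuesday's substrate at 53.1% left.
- The starting tangent meets that level at the knee, 2.76 h.
- Past the knee, I put Tuesday's reagent left at 30 h at about 0.308% of its charge, reckoning with the substrate at its level, so I draw the curve flat by then.
- I commit for Tuesday's to substrate in the lead and to 3.12% double product.
- The forecast says tris adduct for Saturday's, substrate for Tuesday's and first product for Friday's, with 3% double product in Tuesday's, between 1.5% and 5%: “Friday's at 1.2 equiv should likewise be mostly first product.”

- Tuesday's ends at 3.32% double product.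

    reagent + double product ⇌ tris adduct (K = 94.0 /M, k = 23.0 /M/h)
    substrate + reagent → first product (k = 18.0 /M/h)
    first product → side product (k = 0.600 /h)
    reagent + first product → double product (k = 14.0 /M/h)
    crystals ⇌ double product, rate k5*(cs5 - [double product]) while solid is left; crystals form when [double product] > cs5 (solubility = 17.0 mM, k = 12.0 /h)

- Friday's is where the forecast and the flask part: of the species asked about, double product leads with 13.8%, first product stands at 0.460%, and side product holds 75.2%. Tuesday's paid 1.07 per substrate lost. For the neighbour of Tuesday's charged with 0.120 equiv, the reagent price gives 88.8% substrate left, and that flask holds 88.2%.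

The earlier runs and the new flask were generated by integration with constants of no real substance; the scatter is artificial.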